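**Plan**

- Retrosynthesis: the two isovalerate C–O bonds and the C15 oxidation level are removed first. The C9–C11 bond is then cut (sp2–sp3 Suzuki–Miyaura coupling at a C9 enol triflate). Ring A is finally cut at C1–C10 and C4–C5 by a [4+2] disconnection, giving 2,6-dimethyl-1,4-benzoquinone (ring B) and methyl (2E)-penta-2,4-dienoate (C1–C4 plus C19).
- Enabling feature: ring B carries oxygen at C6 and an sp2 carbon at C9 (a masked ketone), 1,4 to each other on either side of the ring-fusion bond C5–C10, with methyls on C8 and C10. This is the imprint of 2,6-dimethylbenzoquinone. The C2–C3(O) unit of ring A is a masked cyclohexene.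
- Forward: ring B is bought and ring A is closed last, in one catalytic enantioselective Diels–Alder step. Then follow C9 triflate, C6 reduction, C4 methylation with lactonisation, C2–C3 epoxidation, side-chain coupling, hydride reduction, acylation and C15 oxidation.
- Stereochemistry: C10 is set by the chiral catalyst. C5 follows by epimerisation next to the C6 ketone, and C6 by hydride attack opposite the C10 methyl. C4 is set by enolate methylation anti to that methyl and locked in a temporary 19,6β-lactone. C3 comes from α-epoxidation and trans-diaxial hydride opening. The 13E alkene is bought.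

Key step: step 1

Remarks on the chemistry:
- Labdane numbering is used for all bicyclic compounds: ring A = C1–C5 and C10; ring B = C5–C10; C17 = methyl on C8; C18 and C19 = carbons on C4 (C19 on the β-face); C20 = methyl on C10; β = the face of the C10 methyl.
- Assumption: the (R)-configured oxazaborolidinium catalyst is written. If its open face selects the other enantiotopic C=C face of 1, the mirror-image catalyst is used with everything else unchanged.
- Assumption: compounds 1, 2 and 12 are purchasable.

**Step 1**
Reactants: 1 2,6-dimethyl-1,4-benzoquinone; 2 methyl (2E)-penta-2,4-dienoate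
Product: 3 methyl (1R,4aS,8aR)-4a,6-dimethyl-5,8-dioxo-1,4,4a,5,8,8a-hexahydronaphthalene-1-carboxylate (cis-fused endo adduct; 10β-Me; 5β-H; 4α-CO2Me; Δ2; Δ7)
Conditions: 20 mol % (R)-1-(2-methylphenyl)-3,3-diphenyltetrahydro-1H,3H-pyrrolo[1,2-c][1,3,2]oxazaborole activated with HN(SO2CF3)2, CH2Cl2, −40 → −20 °C
Reagents that add atoms: none
Why: The oxazaborolidinium cation should bind the less hindered, more basic C6 carbonyl of 1 (flanked by two CH groups), and the diene then adds in a concerted, asynchronous, normal-demand [4+2] cycloaddition; the closest known type is the enantioselective Lewis-acid-catalysed quinone Diels–Alder reaction. Ring A is closed in this single suprafacial event by the two bonds C1–C10 and C4–C5 through an endo six-membered transition state, while ring B arrives intact from the quinone. C10 and C5 are formed cis because of the alkene geometry of 1, and their absolute sense is fixed by the quinone face that the catalyst leaves open. C4 follows from the endo rule and is reset in step 5. The step needs regioselectivity (unsubstituted diene terminus C1 to the methyl-bearing C10, ester-bearing C4 to C5); activation of the C6 carbonyl makes C10 the electrophilic β-carbon, and the smaller CH2 terminus fits the hindered carbon, so both effects point the same way. The two enantiotopic faces of each C=C bond of the symmetric quinone are told apart by the catalyst alone.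

**Step 2**
Reactants: 3 cis-fused adduct
Product: 4 methyl (1R,4aS,8aS)-4a,6-dimethyl-5,8-dioxo-1,4,4a,5,8,8a-hexahydronaphthalene-1-carboxylate (trans-fused; 5α-H; 10β-Me; 4α-CO2Me equatorial)
Conditions: DBU (10 mol %), CH2Cl2, 0 °C
Reagents that add atoms: none
Why: Base-catalysed epimerisation at C5 (α to the C6 ketone, through the cross-conjugated dienolate) should lead to the trans-fused decalin with the ester equatorial as the thermodynamic isomer, while the much less acidic C4–H is left alone.

**Step 3**
Reactants: 4 trans-fused ene-dione ester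
Product: 6 enol triflate ketone (9-OTf; Δ8; 6-oxo; Δ2; 4α-CO2Me; 5α-H), via lithium enolate 5 (not isolated)
Conditions: LiBH(s-Bu)3 (1.05 equiv), THF, −78 °C; then PhNTf2, −78 → 0 °C
Reagents that add atoms: N-phenylbis(trifluoromethanesulfonimide) O=S(=O)(N(c1ccccc1)S(=O)(=O)C(F)(F)F)C(F)(F)F
Why: The bulky hydride should add 1,4 to the ene-dione at the unsubstituted C7 (conjugate reduction), and O-sulfonylation of the regiodefined C9 enolate (enol triflate formation) places the future C8=C9 double bond while the C6 ketone stays.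

**Step 4**
Reactants: 6 enol triflate ketone
Product: 7 6β-alcohol (9-OTf; Δ8; Δ2; 4α-CO2Me)
Conditions: NaBH4, MeOH/CH2Cl2, −40 °C
Reagents that add atoms: none
Why: Borohydride 1,2-reduction of the C6 ketone from the α-face, opposite to the axial C10 methyl, should give the axial 6β-alcohol; ester and enol triflate are inert.

**Step 5**
Reactants: 7 6β-alcohol
Product: 10 lactone triflate (19,6β-olide; 4α-methyl; Δ2; 9-OTf), via dilithium alkoxide enolate 8 (not isolated), via lithium alkoxide 9 (not isolated)
Conditions: LiN(i-Pr)2 (2.2 equiv), THF/DMPU, −78 °C; MeI, −78 °C; then → 0 °C, aq. NH4Cl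
Reagents that add atoms: iodomethane CI
Why: The 6β-alkoxide directs deprotonation of the syn-axial C4–H, and the ester enolate is methylated from the α-face, away from the C10 methyl and the alkoxide (alkylation of a hydroxy-ester dianion); only the resulting 4β-ester can then close onto O6 (lactonisation), which locks C4 and masks O6 and C19.

**Step 6**
Reactants: 10 lactone triflate
Product: 11 2α,3α-epoxy lactone triflate
Conditions: mCPBA, NaHCO3, CH2Cl2, 0 → 23 °C
Reagents that add atoms: 3-chloroperoxybenzoic acid OOC(=O)c1cccc(Cl)c1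
Why: Peracid epoxidation (Prilezhaev reaction) of the only electron-rich alkene should occur on the α-face, because the β-face is covered by the C10 methyl and the lactone bridge; the enol triflate alkene is too electron-poor to react.

**Step 7**
Reactants: 12 (2E)-3-methylpent-2-en-4-yn-1-ol
Product: 13 tert-butyldimethylsilyl ether of 12
Conditions: TBSCl, imidazole, CH2Cl2, 0 → 23 °C
Reagents that add atoms: tert-butyldimethylsilyl chloride CC(C)(C)[Si](C)(C)Cl
Why: Silylation of the primary allylic alcohol gives an ether that is inert to palladium, borane and LiAlH4 in the later steps.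

**Step 8**
Reactants: 13 silyl enyne
Product: 14 tert-butyldimethylsilyl ether of (2E)-3-methylpenta-2,4-dien-1-ol
Conditions: H2 (1 atm), Pd/CaCO3 poisoned with Pb(OAc)2, quinoline, hexane, 23 °C
Reagents that add atoms: none
Why: Semihydrogenation of the terminal alkyne on poisoned palladium should stop at the 1,3-diene and leave the E-trisubstituted alkene untouched.

**Step 9**
Reactants: 11 epoxy lactone triflate; 14 silyl diene
Product: 16 coupled epoxy lactone (C9 side chain CH2CH2C(Me)=CHCH2OTBS; 13E), via B-alkyl-9-BBN borane 15 (not isolated)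
Conditions: 14, 9-BBN-H, THF, 0 → 23 °C; then 11, PdCl2(dppf) (10 mol %), AsPh3, aq. K3PO4, DMF, 50 °C
Reagents that add atoms: none
Why: 9-BBN should add anti-Markovnikov to the terminal vinyl group only, and the B-alkyl Suzuki–Miyaura coupling with the enol triflate forms the C9–C11 bond with the E-alkene retained; epoxide, lactone and silyl ether are tolerated.

**Step 10**
Reactants: 16 coupled epoxy lactone
Product: 17 3α,6β,19-triol (C15 OTBS)
Conditions: LiAlH4 (excess), THF, 0 °C → reflux
Reagents that add atoms: none
Why: LiAlH4 reduces the lactone to the 6β,19-diol and opens the epoxide by hydride attack at C2 (trans-diaxial opening, Fürst–Plattner rule; C3 is neopentyl), which should give the axial 3α-alcohol.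

**Step 11**
Reactants: 17 triol
Product: 18 3α,19-bis(3-methylbutanoate) with free 6β-OH (C15 OTBS)
Conditions: isovaleric anhydride (2.5 equiv), DMAP, pyridine, 0 → 40 °C
Reagents that add atoms: 3-methylbutanoic anhydride CC(C)CC(=O)OC(=O)CC(C)C
Why: DMAP-catalysed acylation should take the primary 19-OH and the 3α-OH, while the 6β-OH, 1,3-diaxial to both the C10 methyl and C19, stays free.

**Step 12**
Reactants: 18 bis-ester silyl ether
Product: 19 15-alcohol (6β-OH free; 3α,19-diester)
Conditions: HF·pyridine, THF/pyridine, 0 → 23 °C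
Reagents that add atoms: none
Why: Acidic fluoride cleaves the primary allylic silyl ether (desilylation) without ester hydrolysis or acyl migration.

**Step 13**
Reactants: 19 allylic alcohol
Product: 20 15-aldehyde (13E enal)
Conditions: MnO2, CH2Cl2, 23 °C
Reagents that add atoms: none
Why: MnO2 oxidises only the allylic primary alcohol (allylic oxidation) and leaves the hindered saturated 6β-OH untouched.

**Step 14**
Reactants: 20 enal
Product: 21 target acid CNP0333611.1
Conditions: NaClO2, NaH2PO4, 2-methylbut-2-ene, t-BuOH/H2O, 0 → 23 °C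
Reagents that add atoms: sodium chlorite [Na+].[O-]Cl=O
Why: Pinnick oxidation converts the enal to the enoic acid without touching the alkenes, the esters or the secondary alcohol.

**Compound list**

1 | 2,6-dimethyl-1,4-benzoquinone | CC1=CC(=O)C=C(C)C1=O | starting material
2 | methyl (2E)-penta-2,4-dienoate | C=C/C=C/C(=O)OC | starting material
3 | methyl (1R,4aS,8aR)-4a,6-dimethyl-5,8-dioxo-1,4,4a,5,8,8a-hexahydronaphthalene-1-carboxylate (cis adduct) | CC1=CC(=O)[C@@H]2[C@H](C(=O)OC)C=CC[C@]2(C)C1=O | intermediate
4 | methyl (1R,4aS,8aS)-4a,6-dimethyl-5,8-dioxo-1,4,4a,5,8,8a-hexahydronaphthalene-1-carboxylate (trans-fused) | CC1=CC(=O)[C@H]2[C@H](C(=O)OC)C=CC[C@]2(C)C1=O | intermediate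
5 | lithium C9 enolate of the 7,8-dihydro derivative of 4 | CC1=C(O[Li])[C@@]2(C)CC=C[C@@H](C(=O)OC)[C@@H]2C(=O)C1 | intermediate
6 | C9 enol triflate, 6-ketone (Δ8, Δ2, 4α-CO2Me, 5α-H, 10β-Me) | CC1=C(OS(=O)(=O)C(F)(F)F)[C@@]2(C)CC=C[C@@H](C(=O)OC)[C@@H]2C(=O)C1 | intermediate
7 | 6β-alcohol of 6 | CC1=C(OS(=O)(=O)C(F)(F)F)[C@@]2(C)CC=C[C@@H](C(=O)OC)[C@@H]2[C@H](O)C1 | intermediate
8 | dilithium 6β-alkoxide / C4 ester enolate of 7 | CC1=C(OS(=O)(=O)C(F)(F)F)[C@@]2(C)CC=CC(=C(O[Li])OC)[C@@H]2[C@H](O[Li])C1 | intermediate
9 | lithium 6β-alkoxide of the 4α-methyl-4β-methoxycarbonyl compound | CC1=C(OS(=O)(=O)C(F)(F)F)[C@@]2(C)CC=C[C@](C)(C(=O)OC)[C@@H]2[C@H](O[Li])C1 | intermediate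
10 | 19,6β-lactone (4α-methyl, Δ2, 9-OTf, Δ8) | CC1=C(OS(=O)(=O)C(F)(F)F)[C@@]2(C)CC=C[C@](C)(C(=O)O3)[C@@H]2[C@H]3C1 | intermediate
11 | 2α,3α-epoxide of 10 | CC1=C(OS(=O)(=O)C(F)(F)F)[C@@]2(C)C[C@H]4O[C@H]4[C@](C)(C(=O)O3)[C@@H]2[C@H]3C1 | intermediate
12 | (2E)-3-methylpent-2-en-4-yn-1-ol | C#C/C(C)=C/CO | starting material
13 | tert-butyldimethylsilyl ether of 12 | C#C/C(C)=C/CO[Si](C)(C)C(C)(C)C | intermediate
14 | tert-butyldimethylsilyl ether of (2E)-3-methylpenta-2,4-dien-1-ol | C=C/C(C)=C/CO[Si](C)(C)C(C)(C)C | intermediate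
15 | B-[(3E)-5-(tert-butyldimethylsilyloxy)-3-methylpent-3-enyl]-9-BBN | C(C/C(C)=C/CO[Si](C)(C)C(C)(C)C)B1C2CCCC1CCC2 | intermediate
16 | coupled 2α,3α-epoxy-19,6β-lactone with C9 side chain (15-OTBS, 13E) | CC1=C(CC/C(C)=C/CO[Si](C)(C)C(C)(C)C)[C@@]2(C)C[C@H]4O[C@H]4[C@](C)(C(=O)O3)[C@@H]2[C@H]3C1 | intermediate
17 | 3α,6β,19-triol (15-OTBS, labda-8,13E-diene) | CC1=C(CC/C(C)=C/CO[Si](C)(C)C(C)(C)C)[C@@]2(C)CC[C@@H](O)[C@](C)(CO)[C@@H]2[C@H](O)C1 | intermediate
18 | 3α,19-bis(3-methylbutanoate), 6β-OH, 15-OTBS | CC1=C(CC/C(C)=C/CO[Si](C)(C)C(C)(C)C)[C@@]2(C)CC[C@@H](OC(=O)CC(C)C)[C@](C)(COC(=O)CC(C)C)[C@@H]2[C@H](O)C1 | intermediate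
19 | 15-alcohol (3α,19-diester, 6β-OH) | CC1=C(CC/C(C)=C/CO)[C@@]2(C)CC[C@@H](OC(=O)CC(C)C)[C@](C)(COC(=O)CC(C)C)[C@@H]2[C@H](O)C1 | intermediate
20 | 15-aldehyde (3α,19-diester, 6β-OH) | CC1=C(CC/C(C)=C/C=O)[C@@]2(C)CC[C@@H](OC(=O)CC(C)C)[C@](C)(COC(=O)CC(C)C)[C@@H]2[C@H](O)C1 | intermediate
21 | (3R,4S,5R,6R,10S)-6-hydroxy-3,19-bis(3-methylbutanoyloxy)labda-8,13E-dien-15-oic acid (CNP0333611.1) | CC1=C(CC/C(C)=C/C(=O)O)[C@@]2(C)CC[C@@H](OC(=O)CC(C)C)[C@](C)(COC(=O)CC(C)C)[C@@H]2[C@H](O)C1 | target

**Step count and risks**

Total step count: 14. Longest linear sequence: 12 steps (steps 1–6 and 9–14).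

Steps most likely to fail:

1. Step 1. The cycloaddition may be slow because the dienoate is electron-poor and its ester competes with the quinone for the Lewis acid, so regio- and enantiocontrol could erode. Fallback: raise the diene HOMO by moving C19 to the alcohol oxidation level. Setting out from 1, commercial (2E)-penta-2,4-dien-1-ol is silylated (TBSCl, imidazole) to tert-butyldimethylsilyl (2E)-penta-2,4-dienyl ether F1. The same catalysed cycloaddition with 1 (1-alkyl dienes are standard partners, same regiochemical sense) should give the silyloxymethyl cis adduct F2. One-pot desilylation and oxidation (CrO3/H2SO4, acetone) gives the carboxylic acid F3, and esterification with TMSCHN2 in MeOH returns to the route at 3.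

2. Step 3. The hydride may attack the C6 carbonyl 1,2 or reduce twice, so the C9 enolate would not form cleanly. Fallback: stepwise redox. Setting out from 4, Zn/AcOH reduces the ene-dione C=C to the saturated trans-dione F4 (C8 epimers). NaBH4 at −78 °C reduces the less hindered C6 ketone from the α-face to the 6β-hydroxy-9-ketone F5. KN(SiMe3)2 (2.2 equiv) with PhNTf2 then triflates the C9 enolate, which can form only toward C8, and the route is rejoined at 7.

3. Step 2. The cis/trans equilibrium may be unfavourable, or the base may move the C2=C3 double bond into conjugation with the ester. Fallback: kinetic instead of thermodynamic control. Setting out from 3, TMSOTf/Et3N gives the cross-conjugated silyl dienol ether F6 (C5=C6). Protonation at −78 °C (HF·pyridine) from the α-face, opposite to the angular methyl, should then give the trans-fused 4, where the route is rejoined.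

**Further compounds**

F1 | step 1 | tert-butyldimethylsilyl (2E)-penta-2,4-dienyl ether | C=C/C=C/CO[Si](C)(C)C(C)(C)C
F2 | step 1 | cis adduct with 4α-CH2OTBS (10β-Me, 5β-H, Δ2, 6,9-dioxo, Δ7) | CC1=CC(=O)[C@@H]2[C@H](CO[Si](C)(C)C(C)(C)C)C=CC[C@]2(C)C1=O
F3 | step 1 | carboxylic acid corresponding to 3 | CC1=CC(=O)[C@@H]2[C@H](C(=O)O)C=CC[C@]2(C)C1=O
F4 | step 3 | saturated trans-fused 6,9-dione ester (7,8-dihydro-4, C8 epimers) | CC1CC(=O)[C@H]2[C@H](C(=O)OC)C=CC[C@]2(C)C1=O
F5 | step 3 | 6β-hydroxy-9-ketone ester (C8 epimers) | CC1C[C@@H](O)[C@H]2[C@H](C(=O)OC)C=CC[C@]2(C)C1=O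
F6 | step 2 | trimethylsilyl dienol ether of 3 (C5=C6, 6-OTMS) | CC1=CC(O[Si](C)(C)C)=C2[C@H](C(=O)OC)C=CC[C@]2(C)C1=O
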